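**Plan**
Retrosynthetic cuts, in order: the primary O–Si bond; ring A hydroquinone back to its 5-O-methyl ether (through the quinone); C4–C4a of lactone ring B; the aryl ester C1–O2; C4–I with C3–O back to a terminal epoxide and then an alkene; the mevalonate ester at O–C4′; C2′–C3′ of the heptenol.
Enabling feature: ring A carries oxygen on C5 and C8 (para) and the carbonyl C1 on C8a. PhI(OAc)2/MeOH therefore turns the 8-hydroxy-5-methoxy arene into a C5-ketal/C8-dienone. In that dienone, C4a–H is the free β-carbon of an enone whose α-carbon C8a bears the ester.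
O2 would be a β-leaving group for any carbanion or metal at C4, so C4 reacts as a radical. A plain arene would be too slow an acceptor for closure through an ester tether.
Forward order: chain, mevalonate ester, epoxide, iodohydrin, aryl ester, dearomatisation of ring A, ring B by radical closure C4→C4a, rearomatisation, O5 demethylation, desilylation.
Stereochemistry: C4′ comes from (R)-propylene oxide and the mevalonate carbinol from (R)-mevalonolactone. C3 is set by hydrolytic kinetic resolution, and no C–O bond at a stereocentre is broken afterwards.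

Key step: step 9

Remark: isocoumarin numbering is used (C1 lactone carbonyl, O2, C3, C4, C4a, C5–C8, C8a; side chain C1′–C5′). Compounds 1, 5, 6 (as THF solution) and 12 are taken as commercial.

Step 1
Reactants: 1 (R)-mevalonolactone
Product: 4 (3R)-5-[(tert-butyldimethylsilyl)oxy]-3-hydroxy-3-methylpentanoic acid, via potassium (R)-mevalonate 2 (not isolated), via silyl ester silyl ether 3 (not isolated)
Conditions: KOH (1.0 equiv), MeOH/H2O, rt, evaporate; TBSCl (2.3 equiv), imidazole, DMF, rt; K2CO3 (1 equiv), MeOH/THF/H2O, rt; aq. KHSO4 to pH 4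
Reagents that add atoms: potassium hydroxide [K+].[OH-]; tert-butyldimethylsilyl chloride CC(C)(C)[Si](C)(C)Cl
Why: Saponification opens the δ-lactone, TBSCl silylates the primary hydroxyl and the carboxylate but not the tertiary hydroxyl, and carbonate cleaves only the labile silyl ester (standard lactone to protected hydroxy acid sequence), so the quaternary stereocentre is not involved.

Step 2
Reactants: 5 (R)-propylene oxide; 6 3-butenylmagnesium bromide
Product: 7 (R)-hept-6-en-2-ol
Conditions: CuI (10 mol%), THF, −30 °C to 0 °C; then 1 M HCl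
Reagents that add atoms: none
Why: The copper-catalysed Grignard opening of a terminal epoxide is an SN2 attack at the unsubstituted carbon, so the C4′–O stereocentre of 5 is carried over unchanged.

Step 3
Reactants: 7 (R)-hept-6-en-2-ol; 4 (3R)-5-[(tert-butyldimethylsilyl)oxy]-3-hydroxy-3-methylpentanoic acid
Product: 8 (2R)-hept-6-en-2-yl (3R)-5-[(tert-butyldimethylsilyl)oxy]-3-hydroxy-3-methylpentanoate
Conditions: DCC, DMAP (0.1 equiv), CH2Cl2, 0 °C to rt
Reagents that add atoms: none
Why: Steglich esterification acylates the secondary alcohol with retention at C4′, while the hindered tertiary hydroxyl of 4 stays free.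

Step 4
Reactants: 8 (2R)-hept-6-en-2-yl ester
Product: 9 (2R)-5-(oxiran-2-yl)pentan-2-yl (3R)-5-[(tert-butyldimethylsilyl)oxy]-3-hydroxy-3-methylpentanoate (both oxirane epimers)
Conditions: mCPBA, CH2Cl2, 0 °C to rt
Reagents that add atoms: 3-chloroperoxybenzoic acid OOC(=O)c1cccc(Cl)c1
Why: Prilezhaev epoxidation of the only alkene; the remote centres give no facial control, so both C3 epimers are expected.

Step 5
Reactants: 9 epoxide (both oxirane epimers)
Product: 10 (2R)-5-[(2R)-oxiran-2-yl]pentan-2-yl (3R)-5-[(tert-butyldimethylsilyl)oxy]-3-hydroxy-3-methylpentanoate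
Conditions: (R,R)-Co(salen)(OAc) [salen = N,N′-bis(3,5-di-tert-butylsalicylidene)cyclohexane-1,2-diaminate] (1 mol%), H2O (0.55 equiv), THF, 0 °C to rt
Reagents that add atoms: none
Why: In this Jacobsen hydrolytic kinetic resolution the (R,R)-catalyst should hydrolyse the (S)-oxirane to the diol and leave the (R)-oxirane, as it does with simple 1,2-epoxyalkanes, which sets C3 by catalyst control.

Step 6
Reactants: 10 (R)-epoxide
Product: 11 (2R,6R)-6-hydroxy-7-iodoheptan-2-yl (3R)-5-[(tert-butyldimethylsilyl)oxy]-3-hydroxy-3-methylpentanoate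
Conditions: LiI (1.5 equiv), AcOH (1.5 equiv), THF, rt
Reagents that add atoms: lithium iodide [Li+].[I-]
Why: Lithium halide/acetic acid opening of a terminal epoxide is an SN2 attack of iodide at the primary carbon C4, so the C3–O bond and its configuration are kept.

Step 7
Reactants: 11 iodohydrin; 12 2-hydroxy-5-methoxybenzoic acid
Product: 13 (2R,6R)-1-iodo-6-{[(3R)-5-[(tert-butyldimethylsilyl)oxy]-3-hydroxy-3-methylpentanoyl]oxy}heptan-2-yl 2-hydroxy-5-methoxybenzoate
Conditions: DCC, DMAP (0.1 equiv), CH2Cl2, 0 °C
Reagents that add atoms: none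
Why: Steglich esterification forms C1–O2 without breaking the C3–O bond (retention), and the hydrogen-bonded ortho-phenol of 12 and the tertiary hydroxyl are much poorer acyl acceptors than the secondary alcohol.

Step 8
Reactants: 13 iodo ester
Product: 14 (2R,6R)-1-iodo-6-{[(3R)-5-[(tert-butyldimethylsilyl)oxy]-3-hydroxy-3-methylpentanoyl]oxy}heptan-2-yl 3,3-dimethoxy-6-oxocyclohexa-1,4-diene-1-carboxylate
Conditions: PhI(OAc)2 (1.05 equiv), MeOH, 0 °C; used without delay
Reagents that add atoms: methanol CO
Why: Hypervalent-iodine oxidative dearomatisation of a p-methoxyphenol in methanol (quinone monoketal formation) places the second methoxy group on C5 para to the phenol oxygen and should be much faster than oxidation at the alkyl iodide.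

Step 9
Reactants: 14 dienone ketal
Product: 16 (2R)-5-[(3R)-8-hydroxy-5-methoxy-1-oxo-3,4-dihydro-1H-isochromen-3-yl]pentan-2-yl (3R)-5-[(tert-butyldimethylsilyl)oxy]-3-hydroxy-3-methylpentanoate, via keto lactone ketal 15 (not isolated)
Conditions: (Me3Si)3SiH (1.5 equiv) + AIBN (0.3 equiv) in PhH added over 10 h by syringe pump to 14 (1 mM) in PhH, 80 °C; concentrate; PPTS (0.1 equiv), CH2Cl2, rt
Reagents that add atoms: none
Why: The silyl radical abstracts iodine from C4, and the nucleophilic primary C4 radical adds to C4a, the unsubstituted β-carbon of the C8 enone whose α-carbon C8a bears the ester; the resulting C8a radical, stabilised by both carbonyl groups, takes hydrogen from the silane and carries the chain (reductive Giese-type radical cyclisation). The closest known reaction type is the formal radical cyclisation onto a benzene ring, in which a p-alkoxyphenol is dearomatised to a cross-conjugated dienone ketal, cyclised with a stannane or silane and rearomatised with acid. Ring B closes in the 6-endo-trig mode, because the 5-exo alternative at C8a would attack a fully substituted α-carbon and leave an unstabilised radical, and the C6=C7 bond is out of reach of the tether. The two new centres C4a and C8a of 15 need no control, since PPTS expels one methanol from C5 and enolises C8, which erases both and returns aromatic ring A; C3 is untouched because the radical sits on the neighbouring carbon and the 1,2-acyloxy shift should be slower than closure onto this acceptor. The step needs closure to outrun hydrogen transfer and intermolecular addition even though the ester must first reach its less populated E rotamer, and this is secured by the doubly activated acceptor, the slow hydrogen donor (Me3Si)3SiH, 80 °C and millimolar concentration with slow addition.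

Step 10
Reactants: 16 8-hydroxy-5-methoxy lactone
Product: 18 (2R)-5-[(3R)-5,8-dihydroxy-1-oxo-3,4-dihydro-1H-isochromen-3-yl]pentan-2-yl (3R)-5-[(tert-butyldimethylsilyl)oxy]-3-hydroxy-3-methylpentanoate, via lactone quinone 17 (not isolated)
Conditions: PhI(OAc)2 (1.1 equiv), MeCN/H2O 4:1, 0 °C; then aq. Na2S2O4, EtOAc, rt
Reagents that add atoms: water O
Why: Hypervalent-iodine oxidation of a p-methoxyphenol in water gives the C5 hemiketal, which loses methanol to the p-quinone (oxidative demethylation), and dithionite reduces the quinone to the hydroquinone under near-neutral conditions that spare all three ester groups.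

Step 11
Reactants: 18 silyl ether
Product: 19 (2R)-5-[(3R)-5,8-dihydroxy-1-oxo-3,4-dihydro-1H-isochromen-3-yl]pentan-2-yl (3R)-3,5-dihydroxy-3-methylpentanoate (target)
Conditions: HF·pyridine, pyridine, THF, 0 °C
Reagents that add atoms: none
Why: Buffered fluoride cleavage of the primary silyl ether avoids a free alkoxide, which would otherwise attack the side-chain ester and expel the C4′ alcohol as mevalonolactone forms.

**Compound list**
1 | (R)-mevalonolactone | C[C@@]1(O)CCOC(=O)C1 | starting material
2 | potassium (R)-mevalonate | [K+].[O-]C(=O)C[C@](C)(O)CCO | intermediate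
3 | tert-butyldimethylsilyl (3R)-5-[(tert-butyldimethylsilyl)oxy]-3-hydroxy-3-methylpentanoate | CC(C)(C)[Si](C)(C)OC(=O)C[C@](C)(O)CCO[Si](C)(C)C(C)(C)C | intermediate
4 | (3R)-5-[(tert-butyldimethylsilyl)oxy]-3-hydroxy-3-methylpentanoic acid | OC(=O)C[C@](C)(O)CCO[Si](C)(C)C(C)(C)C | intermediate
5 | (R)-propylene oxide | C[C@@H]1CO1 | starting material
6 | 3-butenylmagnesium bromide | C=CCC[Mg]Br | starting material
7 | (R)-hept-6-en-2-ol | C[C@@H](O)CCCC=C | intermediate
8 | (2R)-hept-6-en-2-yl (3R)-5-[(tert-butyldimethylsilyl)oxy]-3-hydroxy-3-methylpentanoate | C[C@H](CCCC=C)OC(=O)C[C@](C)(O)CCO[Si](C)(C)C(C)(C)C | intermediate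
9 | (2R)-5-(oxiran-2-yl)pentan-2-yl ester, both oxirane epimers | C[C@H](CCCC1CO1)OC(=O)C[C@](C)(O)CCO[Si](C)(C)C(C)(C)C | intermediate
10 | (2R)-5-[(2R)-oxiran-2-yl]pentan-2-yl ester | C[C@H](CCC[C@@H]1CO1)OC(=O)C[C@](C)(O)CCO[Si](C)(C)C(C)(C)C | intermediate
11 | (2R,6R)-6-hydroxy-7-iodoheptan-2-yl ester (iodohydrin) | C[C@H](CCC[C@@H](O)CI)OC(=O)C[C@](C)(O)CCO[Si](C)(C)C(C)(C)C | intermediate
12 | 2-hydroxy-5-methoxybenzoic acid | COc1ccc(O)c(C(=O)O)c1 | starting material
13 | (2R,6R)-iodo diester, 2-hydroxy-5-methoxybenzoate at C3–O | C[C@H](CCC[C@H](CI)OC(=O)c1cc(OC)ccc1O)OC(=O)C[C@](C)(O)CCO[Si](C)(C)C(C)(C)C | intermediate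
14 | 3,3-dimethoxy-6-oxocyclohexa-1,4-diene-1-carboxylate of the iodohydrin (dienone ketal) | C[C@H](CCC[C@H](CI)OC(=O)C1=CC(OC)(OC)C=CC1=O)OC(=O)C[C@](C)(O)CCO[Si](C)(C)C(C)(C)C | intermediate
15 | (3R)-5,5-dimethoxy-1,8-dioxo-3,4,4a,5,8,8a-hexahydro-1H-isochromen-3-yl compound (C4a/C8a not defined) | C[C@H](CCC[C@@H]1CC2C(C(=O)O1)C(=O)C=CC2(OC)OC)OC(=O)C[C@](C)(O)CCO[Si](C)(C)C(C)(C)C | intermediate
16 | (3R)-8-hydroxy-5-methoxy-3,4-dihydroisocoumarin, side-chain ester silylated | C[C@H](CCC[C@@H]1Cc2c(OC)ccc(O)c2C(=O)O1)OC(=O)C[C@](C)(O)CCO[Si](C)(C)C(C)(C)C | intermediate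
17 | (3R)-1,5,8-trioxo-3,4,5,8-tetrahydro-1H-isochromen-3-yl compound (lactone quinone) | C[C@H](CCC[C@@H]1CC2=C(C(=O)O1)C(=O)C=CC2=O)OC(=O)C[C@](C)(O)CCO[Si](C)(C)C(C)(C)C | intermediate
18 | 5″-O-TBS ether of the target | C[C@H](CCC[C@@H]1Cc2c(O)ccc(O)c2C(=O)O1)OC(=O)C[C@](C)(O)CCO[Si](C)(C)C(C)(C)C | intermediate
19 | CNP0591388.1 | C[C@H](CCC[C@@H]1Cc2c(O)ccc(O)c2C(=O)O1)OC(=O)C[C@](C)(O)CCO | target

Total step count: 11. Longest linear sequence: 10 (steps 2–11, or step 1 followed by steps 3–11).

**Steps most likely to fail**

1. Step 9. The C4 radical may be lost before the ester has turned into the E rotamer needed for closure. The competing processes are hydrogen transfer from the silane, a 1,5-hydrogen shift along the chain, 1,2-acyloxy migration, and addition to a second dienone molecule.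
The fallback sets out from epoxide 10 and comes back at quinone 17. Compound 10 and commercial 2,5-dimethoxybenzoic acid are joined by carboxylate-directed ortho C–H alkylation with Pd(OAc)2, N-acetyl-tert-leucine and KOAc in (CF3)2CHOH at 75 °C. The palladacycle opens the epoxide at its CH2 terminus with retention at C3, and the alkoxide lactonises in the same flask. This should give the 5,8-dimethoxy lactone F1. Oxidative demethylation of both ethers with (NH4)2Ce(NO3)6 in MeCN/H2O at 0 °C then gives 17.

2. Step 7. Three things may go wrong: self-acylation of the phenolic acid, slow acyl transfer from the hydrogen-bonded salicylate, and base-induced re-closure of the iodohydrin to the epoxide.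
The fallback sets out from 12 (with 11) and comes back at 13. The phenol is masked first: Ac2O/pyridine converts 12 into 2-acetoxy-5-methoxybenzoic acid F2. This acid has no free phenol and no internal hydrogen bond, and it is coupled with 11 (DCC, DMAP) to the O-acetyl iodo diester F3. Brief treatment with NH3 in MeOH at 0 °C cleaves the activated aryl acetate chemoselectively and gives 13.

3. Step 1. The mevalonate may re-lactonise during silylation or on acidification, driven by the gem-disubstituted carbon.
The fallback sets out from 2 and comes back at 4. The carboxylate is capped before any silylation: BnBr in DMF alkylates 2 to benzyl (R)-mevalonate F4. TBSCl/imidazole then silylates the primary hydroxyl to benzyl (3R)-5-[(tert-butyldimethylsilyl)oxy]-3-hydroxy-3-methylpentanoate F5. Neutral hydrogenolysis (H2, Pd/C, EtOAc) releases 4.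

**Further compounds**
F1 | step 9 | (2R)-5-[(3R)-5,8-dimethoxy-1-oxo-3,4-dihydro-1H-isochromen-3-yl]pentan-2-yl (3R)-5-[(tert-butyldimethylsilyl)oxy]-3-hydroxy-3-methylpentanoate | C[C@H](CCC[C@@H]1Cc2c(OC)ccc(OC)c2C(=O)O1)OC(=O)C[C@](C)(O)CCO[Si](C)(C)C(C)(C)C
F2 | step 7 | 2-acetoxy-5-methoxybenzoic acid | COc1ccc(OC(C)=O)c(C(=O)O)c1
F3 | step 7 | O-acetyl derivative of 13 | C[C@H](CCC[C@H](CI)OC(=O)c1cc(OC)ccc1OC(C)=O)OC(=O)C[C@](C)(O)CCO[Si](C)(C)C(C)(C)C
F4 | step 1 | benzyl (R)-mevalonate | O=C(C[C@](C)(O)CCO)OCc1ccccc1
F5 | step 1 | benzyl (3R)-5-[(tert-butyldimethylsilyl)oxy]-3-hydroxy-3-methylpentanoate | O=C(C[C@](C)(O)CCO[Si](C)(C)C(C)(C)C)OCc1ccccc1
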